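The hindered C3'–C8'' biaryl bond is never made by coupling. Ring B is cut back to a 2-pyrone and an alkyne already bonded to ring D. In one operation, an inverse-demand Diels–Alder/retro-Diels–Alder sequence forms C2'–C3' and C4'–C5', expels CO2 and delivers aromatic ring B with the C4' and C5' methoxyls and an ester at C1'. It exploits the ring B pattern, in which acyl carbon C1' lies para to the C4' methoxyl and C8'' of ring D sits at C3' beside it. The precursors are tri-O-benzylapigenin bearing a methoxyethynyl group at C8'' and methyl 3-methoxycoumalate. The ester then serves to build rings A and C.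

Key step: step 7

Remark: biflavone locants are used (unit 1: rings A and C plus ring B, primed; unit 2: rings D, E and F, doubly and triply primed), pyrones are numbered O1, C2(=O) to C6, the target SMILES defines no configuration at the C3'–C8'' axis so all biaryls are treated as racemic or freely rotating, and adduct 13 is racemic (one enantiomer drawn).

**Route**

Step 1
Reactants: 1 methyl coumalate (methyl 6-oxo-6H-pyran-3-carboxylate)
Product: 2 methyl 5-bromo-6-oxo-6H-pyran-3-carboxylate (methyl 3-bromocoumalate)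
Conditions: Br2, CH2Cl2, 0 °C to rt; then Et3N, 0 °C
Reagents that add atoms: bromine, BrBr
Why: Electrophilic attack of bromine at pyrone C3, the position activated by the ring oxygen through the diene (C5 is blocked by the ester), followed by loss of HBr to triethylamine, should restore the pyrone with bromine at C3, the usual course of 2-pyrone bromination.

Step 2
Reactants: 2 methyl 5-bromo-6-oxo-6H-pyran-3-carboxylate
Product: 4 methyl 5-hydroxy-6-oxo-6H-pyran-3-carboxylate, via pyronyl pinacolboronate 3 (not isolated)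
Conditions: B2pin2, PdCl2(dppf) (cat.), KOAc, 1,4-dioxane, 80 °C; filter, concentrate; then KHSO5 (as 2KHSO5·KHSO4·K2SO4), acetone–H2O, 0 °C
Reagents that add atoms: potassium peroxymonosulfate, [K+].[O-]S(=O)(=O)OO
Why: Miyaura borylation of the alkenyl bromide with the weak base KOAc, then oxidative migration of carbon from boron to oxygen under acidic peroxymonosulfate, should give the enol, which rests as the 3-hydroxypyrone; this detour is chosen because methoxide cannot displace a bromide alpha to the lactone carbonyl and would instead open the ring at C6.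

Step 3
Reactants: 4 methyl 5-hydroxy-6-oxo-6H-pyran-3-carboxylate
Product: 5 methyl 5-methoxy-6-oxo-6H-pyran-3-carboxylate (methyl 3-methoxycoumalate)
Conditions: MeI, K2CO3, acetone, rt
Reagents that add atoms: iodomethane, CI
Why: O-Alkylation of the acidic enol hydroxyl with a carbonate base in an aprotic solvent is the established way from 3-hydroxy-2-pyrones to their methyl ethers, and the anionic pyrone resists ring opening.

Step 4
Reactants: 6 apigenin
Product: 7 5,7-bis(benzyloxy)-2-[4-(benzyloxy)phenyl]-4H-chromen-4-one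
Conditions: BnBr (excess), K2CO3, DMF, 80 °C
Reagents that add atoms: benzyl bromide, BrCc1ccccc1
Why: Williamson etherification, in which the hydrogen-bonded C5'' hydroxyl reacts last, so an excess of bromide in hot DMF should carry all three phenols to the ether.

Step 5
Reactants: 7 5,7-bis(benzyloxy)-2-[4-(benzyloxy)phenyl]-4H-chromen-4-one
Product: 8 5,7-bis(benzyloxy)-2-[4-(benzyloxy)phenyl]-8-iodo-4H-chromen-4-one
Conditions: N-iodosuccinimide, CF3CO2H (cat.), MeCN–CH2Cl2, 0 °C to rt, dark
Reagents that add atoms: N-iodosuccinimide, O=C1CCC(=O)N1I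
Why: Electrophilic aromatic iodination should go to C8'' of ring D, which is activated by the C7'' ether and the ring oxygen, because C6'' lies between two benzyloxy groups and is usually taken only when the C5'' hydroxyl is free.

Step 6
Reactants: 8 5,7-bis(benzyloxy)-2-[4-(benzyloxy)phenyl]-8-iodo-4H-chromen-4-one; 9 chloroacetaldehyde dimethyl acetal
Product: 12 5,7-bis(benzyloxy)-2-[4-(benzyloxy)phenyl]-8-(methoxyethynyl)-4H-chromen-4-one, via lithium methoxyacetylide 10 (not isolated), via methoxyethynylzinc chloride 11 (not isolated)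
Conditions: 9, LiNEt2 (from n-BuLi and Et2NH, just under 3 equiv per 9), THF, 0 °C; ZnCl2, 0 °C; then 8, Pd(PPh3)4 (cat.), THF, rt to 45 °C; NaHCO3 work-up, Et3N-deactivated silica
Reagents that add atoms: none
Why: Negishi coupling, in which two eliminations and one deprotonation by LiNEt2 turn acetal 9 into the lithium acetylide, ZnCl2 tames it to an alkynylzinc that does not add to the flavone, and zerovalent palladium joins it to the aryl iodide, a reaction type established for alkoxyethynylzinc halides.

Step 7
Reactants: 5 methyl 5-methoxy-6-oxo-6H-pyran-3-carboxylate; 12 5,7-bis(benzyloxy)-2-[4-(benzyloxy)phenyl]-8-(methoxyethynyl)-4H-chromen-4-one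
Product: 14 methyl 3-{5,7-bis(benzyloxy)-2-[4-(benzyloxy)phenyl]-4-oxo-4H-chromen-8-yl}-4,5-dimethoxybenzoate, via bridged lactone adduct 13 (not isolated)
Conditions: 5 (2 equiv), toluene, 130 °C, sealed tube, Ar
Reagents that add atoms: none
Why: The pyrone, made electron-poor by its C5 ester, acts as the 4π partner through C3–C6 and the ynol ether as the electron-rich 2π partner in a concerted, asynchronous [4+2] cycloaddition of inverse electron demand to bridged lactone 13, which at the same temperature expels CO2 in a retro-[4+2] step and leaves the benzene ring. The closest known reaction type is the benzannulation of methyl coumalate with electron-rich alkynes (ynamines) and alkenes (enol ethers, ketene acetals), so the reaction class is established and only this pairing of a 3-alkoxypyrone with an aryl ynol ether is untried. Ring B is closed by the intermolecular cycloaddition itself, both new bonds (C2'–C3' from pyrone C6, C4'–C5' from pyrone C3) joining the diene termini to the two alkyne carbons, and the six-membered ring becomes aromatic when the lactone bridge leaves. No stereocentre remains, since the two bridgeheads of 13 vanish with CO2 and the biaryl axis is not a defined element of the target. The selectivity needed is regiochemical, ring D having to end up meta to the ester and beside the new methoxyl; it is secured because oxygen donation makes the aryl-bearing alkyne carbon the nucleophilic terminus, which bonds to pyrone C6 (the most electrophilic terminus, beta to the ester and attached to the ring oxygen), and sterics agree, since the hindered aryl terminus meets the unsubstituted C6–H. A methyl ynol ether has no beta hydrogen and cannot collapse to a ketene on heating, and the benzyl ethers, flavone and methyl ester are inert under neutral thermal conditions.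

Step 8
Reactants: 15 2',4',6'-trihydroxyacetophenone
Product: 16 1-[2,4-bis(benzyloxy)-6-hydroxyphenyl]ethan-1-one
Conditions: BnBr (2 equiv), K2CO3, acetone, reflux
Reagents that add atoms: benzyl bromide, BrCc1ccccc1
Why: Williamson etherification with two equivalents of bromide should spare one ortho hydroxyl, whose hydrogen bond to the acetyl carbonyl makes it the least nucleophilic of the three phenols.

Step 9
Reactants: 14 methyl 3-{5,7-bis(benzyloxy)-2-[4-(benzyloxy)phenyl]-4-oxo-4H-chromen-8-yl}-4,5-dimethoxybenzoate; 16 1-[2,4-bis(benzyloxy)-6-hydroxyphenyl]ethan-1-one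
Product: 17 1-[2,4-bis(benzyloxy)-6-hydroxyphenyl]-3-(3-{5,7-bis(benzyloxy)-2-[4-(benzyloxy)phenyl]-4-oxo-4H-chromen-8-yl}-4,5-dimethoxyphenyl)propane-1,3-dione
Conditions: 16 (2 equiv), LiN(SiMe3)2 (6 equiv), THF, −78 to −10 °C; then 14, −78 °C to rt; 1 M HCl
Reagents that add atoms: none
Why: Crossed Claisen condensation, in which the lithium dianion (phenoxide and ketone enolate) of 16 adds to the unhindered methyl ester of 14 and a third equivalent of base drains the equilibrium by deprotonating the 1,3-diketone, while the flavone of unit 2 offers no acidic hydrogen and only a weakly electrophilic vinylogous ester.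

Step 10
Reactants: 17 the 1,3-diketone
Product: 18 5,7-bis(benzyloxy)-2-(3-{5,7-bis(benzyloxy)-2-[4-(benzyloxy)phenyl]-4-oxo-4H-chromen-8-yl}-4,5-dimethoxyphenyl)-4H-chromen-4-one
Conditions: TsOH·H2O (cat.), toluene, 100 °C
Reagents that add atoms: none
Why: Acid-catalysed cyclodehydration, in which the free ortho phenol adds to the aryl ketone carbonyl (6-exo-trig) and loss of water gives the aromatic pyranone ring C, under conditions that leave benzyl and methyl ethers alone.

Step 11
Reactants: 18 the pentabenzyl biflavone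
Product: 19 5'-methoxybilobetin
Conditions: H2 (1 atm), Pd/C (10% palladium on carbon), THF–MeOH, rt
Reagents that add atoms: none
Why: Hydrogenolysis of the five benzylic C–O bonds over palladium spares the aryl methyl ethers and, at one atmosphere and room temperature, the pyranone double bonds, and it generates no benzyl cation that could alkylate the electron-rich rings A and D.

**Compound list**

1 | methyl coumalate (methyl 6-oxo-6H-pyran-3-carboxylate) | COC(=O)C1=COC(=O)C=C1 | starting material
2 | methyl 5-bromo-6-oxo-6H-pyran-3-carboxylate | COC(=O)C1=COC(=O)C(Br)=C1 | intermediate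
3 | methyl 6-oxo-5-(4,4,5,5-tetramethyl-1,3,2-dioxaborolan-2-yl)-6H-pyran-3-carboxylate (not isolated) | COC(=O)C1=COC(=O)C(B2OC(C)(C)C(C)(C)O2)=C1 | intermediate
4 | methyl 5-hydroxy-6-oxo-6H-pyran-3-carboxylate | COC(=O)C1=COC(=O)C(O)=C1 | intermediate
5 | methyl 5-methoxy-6-oxo-6H-pyran-3-carboxylate | COC(=O)C1=COC(=O)C(OC)=C1 | intermediate
6 | apigenin | O=c1cc(-c2ccc(O)cc2)oc2cc(O)cc(O)c12 | starting material
7 | 5,7-bis(benzyloxy)-2-[4-(benzyloxy)phenyl]-4H-chromen-4-one | O=c1cc(-c2ccc(OCc3ccccc3)cc2)oc2cc(OCc3ccccc3)cc(OCc3ccccc3)c12 | intermediate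
8 | 5,7-bis(benzyloxy)-2-[4-(benzyloxy)phenyl]-8-iodo-4H-chromen-4-one | O=c1cc(-c2ccc(OCc3ccccc3)cc2)oc2c(I)c(OCc3ccccc3)cc(OCc3ccccc3)c12 | intermediate
9 | chloroacetaldehyde dimethyl acetal | COC(CCl)OC | starting material
10 | lithium methoxyacetylide (not isolated) | [Li]C#COC | intermediate
11 | (methoxyethynyl)zinc chloride (not isolated) | Cl[Zn]C#COC | intermediate
12 | 5,7-bis(benzyloxy)-2-[4-(benzyloxy)phenyl]-8-(methoxyethynyl)-4H-chromen-4-one | COC#Cc1c(OCc2ccccc2)cc(OCc2ccccc2)c2c(=O)cc(-c3ccc(OCc4ccccc4)cc3)oc12 | intermediate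
13 | methyl 7-{5,7-bis(benzyloxy)-2-[4-(benzyloxy)phenyl]-4-oxo-4H-chromen-8-yl}-4,8-dimethoxy-3-oxo-2-oxabicyclo[2.2.2]octa-5,7-diene-6-carboxylate (racemic, one enantiomer drawn; not isolated) | COC(=O)C1=C[C@]2(OC)C(=O)O[C@H]1C(c1c(OCc3ccccc3)cc(OCc3ccccc3)c3c(=O)cc(-c4ccc(OCc5ccccc5)cc4)oc13)=C2OC | intermediate
14 | methyl 3-{5,7-bis(benzyloxy)-2-[4-(benzyloxy)phenyl]-4-oxo-4H-chromen-8-yl}-4,5-dimethoxybenzoate | COC(=O)c1cc(OC)c(OC)c(-c2c(OCc3ccccc3)cc(OCc3ccccc3)c3c(=O)cc(-c4ccc(OCc5ccccc5)cc4)oc23)c1 | intermediate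
15 | 2',4',6'-trihydroxyacetophenone | CC(=O)c1c(O)cc(O)cc1O | starting material
16 | 1-[2,4-bis(benzyloxy)-6-hydroxyphenyl]ethan-1-one | CC(=O)c1c(O)cc(OCc2ccccc2)cc1OCc1ccccc1 | intermediate
17 | 1-[2,4-bis(benzyloxy)-6-hydroxyphenyl]-3-(3-{5,7-bis(benzyloxy)-2-[4-(benzyloxy)phenyl]-4-oxo-4H-chromen-8-yl}-4,5-dimethoxyphenyl)propane-1,3-dione | COc1cc(C(=O)CC(=O)c2c(O)cc(OCc3ccccc3)cc2OCc2ccccc2)cc(-c2c(OCc3ccccc3)cc(OCc3ccccc3)c3c(=O)cc(-c4ccc(OCc5ccccc5)cc4)oc23)c1OC | intermediate
18 | 5,7-bis(benzyloxy)-2-(3-{5,7-bis(benzyloxy)-2-[4-(benzyloxy)phenyl]-4-oxo-4H-chromen-8-yl}-4,5-dimethoxyphenyl)-4H-chromen-4-one | COc1cc(-c2cc(=O)c3c(OCc4ccccc4)cc(OCc4ccccc4)cc3o2)cc(-c2c(OCc3ccccc3)cc(OCc3ccccc3)c3c(=O)cc(-c4ccc(OCc5ccccc5)cc4)oc23)c1OC | intermediate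
19 | 5'-methoxybilobetin | COc1cc(-c2cc(=O)c3c(O)cc(O)cc3o2)cc(-c2c(O)cc(O)c3c(=O)cc(-c4ccc(O)cc4)oc23)c1OC | target

**Step count and risk**

Total step count: 11.
Longest linear sequence: 7 steps (1, 2, 3, 7, 9, 10, 11 from methyl coumalate, or 4, 5, 6, 7, 9, 10, 11 from apigenin).

Steps most likely to fail:

Step 7. The cycloaddition may be too slow with a pyrone whose C3 methoxyl raises its acceptor orbital, so that thermal oligomerisation or adventitious hydration of the ynol ether outruns it, or the partners may pair in the wrong orientation. The fallback gives up the ring construction and makes the biaryl bond by cross-coupling. It sets out from iodide 8. Miyaura borylation (B2pin2, PdCl2(dppf), KOAc, dioxane, 90 °C) should give 5,7-bis(benzyloxy)-2-[4-(benzyloxy)phenyl]-8-(4,4,5,5-tetramethyl-1,3,2-dioxaborolan-2-yl)-4H-chromen-4-one F1. Suzuki–Miyaura coupling of F1 with purchased methyl 3-bromo-4,5-dimethoxybenzoate (COC(=O)c1cc(Br)c(OC)c(OC)c1; Pd(OAc)2, SPhos, K3PO4, toluene–H2O, 90 °C) comes back to the route at benzoate 14.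

Step 2. The pyrone ring may be opened by acetate or water at 80 °C, the alpha-boryl lactone may lose boron to a proton before it is oxidised, or the enol may be over-oxidised. The fallback brings the C5' oxygen in only after the benzene ring exists. It sets out from bromopyrone 2 and ynol ether 12. The same cycloaddition with CO2 loss (toluene, 120 °C), now with a more electron-poor diene, should pass through methyl 7-{5,7-bis(benzyloxy)-2-[4-(benzyloxy)phenyl]-4-oxo-4H-chromen-8-yl}-4-bromo-8-methoxy-3-oxo-2-oxabicyclo[2.2.2]octa-5,7-diene-6-carboxylate F2 (not isolated) to methyl 3-{5,7-bis(benzyloxy)-2-[4-(benzyloxy)phenyl]-4-oxo-4H-chromen-8-yl}-5-bromo-4-methoxybenzoate F3. Palladium-catalysed C–O coupling of this robust aryl bromide with methanol (Pd2(dba)3, tBuBrettPhos, Cs2CO3, MeOH, toluene, 80 °C) comes back at benzoate 14.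

Step 9. The dianion of 16 may add too slowly to an electron-rich ester and simply be protonated on work-up, or may be diverted by addition to the pyranone of unit 2. The fallback makes the C–C bond intramolecularly. It sets out from benzoate 14. Saponification (LiOH, THF–MeOH–H2O, 50 °C) should give 3-{5,7-bis(benzyloxy)-2-[4-(benzyloxy)phenyl]-4-oxo-4H-chromen-8-yl}-4,5-dimethoxybenzoic acid F4. Esterification with phenol 16 (EDC·HCl, DMAP, CH2Cl2, rt) should give 2-acetyl-3,5-bis(benzyloxy)phenyl 3-{5,7-bis(benzyloxy)-2-[4-(benzyloxy)phenyl]-4-oxo-4H-chromen-8-yl}-4,5-dimethoxybenzoate F5. Baker–Venkataraman acyl shift from oxygen to carbon (KOtBu, THF, 0 °C to rt) comes back at diketone 17.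

**Further compounds**

F1 | step 7 | 5,7-bis(benzyloxy)-2-[4-(benzyloxy)phenyl]-8-(4,4,5,5-tetramethyl-1,3,2-dioxaborolan-2-yl)-4H-chromen-4-one | CC1(C)OB(c2c(OCc3ccccc3)cc(OCc3ccccc3)c3c(=O)cc(-c4ccc(OCc5ccccc5)cc4)oc23)OC1(C)C
F2 | step 2 | methyl 7-{5,7-bis(benzyloxy)-2-[4-(benzyloxy)phenyl]-4-oxo-4H-chromen-8-yl}-4-bromo-8-methoxy-3-oxo-2-oxabicyclo[2.2.2]octa-5,7-diene-6-carboxylate (racemic, one enantiomer drawn) | COC(=O)C1=C[C@]2(Br)C(=O)O[C@H]1C(c1c(OCc3ccccc3)cc(OCc3ccccc3)c3c(=O)cc(-c4ccc(OCc5ccccc5)cc4)oc13)=C2OC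
F3 | step 2 | methyl 3-{5,7-bis(benzyloxy)-2-[4-(benzyloxy)phenyl]-4-oxo-4H-chromen-8-yl}-5-bromo-4-methoxybenzoate | COC(=O)c1cc(Br)c(OC)c(-c2c(OCc3ccccc3)cc(OCc3ccccc3)c3c(=O)cc(-c4ccc(OCc5ccccc5)cc4)oc23)c1
F4 | step 9 | 3-{5,7-bis(benzyloxy)-2-[4-(benzyloxy)phenyl]-4-oxo-4H-chromen-8-yl}-4,5-dimethoxybenzoic acid | COc1cc(C(=O)O)cc(-c2c(OCc3ccccc3)cc(OCc3ccccc3)c3c(=O)cc(-c4ccc(OCc5ccccc5)cc4)oc23)c1OC
F5 | step 9 | 2-acetyl-3,5-bis(benzyloxy)phenyl 3-{5,7-bis(benzyloxy)-2-[4-(benzyloxy)phenyl]-4-oxo-4H-chromen-8-yl}-4,5-dimethoxybenzoate | COc1cc(C(=O)Oc2cc(OCc3ccccc3)cc(OCc3ccccc3)c2C(C)=O)cc(-c2c(OCc3ccccc3)cc(OCc3ccccc3)c3c(=O)cc(-c4ccc(OCc5ccccc5)cc4)oc23)c1OC
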